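**Retrosynthetic overview**

1. The target is (4R)-5,9,14-trimethyl-4-nonyl-1,5,9,14-tetraazacycloheptadecan-2-one. Ring numbering: N1(H), C2(=O), C3, C4 (stereocentre, nonyl), N5(Me), C6, C7, C8, N9(Me), C10–C13, N14(Me), C15–C17. The 17-membered ring is the only ring and is closed last, at C7–C8.
2. Enabling feature: the segment N5–C6–C7–C8–N9 is a 1,3-diamine (a Mannich pattern at the amine oxidation level) whose two nitrogens are tertiary N-methyl amines, while the only carbonyl of the ring is the secondary N1–H lactam. C8 can therefore come from an N9-formyl group and C6–C7 from an N5-acetyl group, two tertiary amides that an iridium/silane catalyst activates beside the lactam.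
3. Key disconnection: reductive Mannich macrocyclisation of the open-chain formamide/acetamide. The formyl carbon becomes the C8 electrophile, the acetyl CH3 the C7 nucleophile and the acetyl C=O becomes C6; both oxygen atoms leave in the same operation.
4. The open chain is cut at the N1–C2 amide into (3R)-3-[acetyl(methyl)amino]dodecanoic acid and a formyl-capped triamine. The acid comes from decanal, with C4 set by titanium-enolate addition to an N-tert-butanesulfinyl imine; the triamine comes from N,N'-dimethylbutane-1,4-diamine and acrylonitrile.
5. Order of ring formation: no ring exists before the last step. Formyl and acetyl serve as protecting groups in the coupling and as the carbon source of C6–C8.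

Key step: step 11

Assumption: the sense of induction in step 5 is taken from the closed, titanium-chelated chair model, by which the (R)-sulfinyl imine of a linear aldehyde should give the 3R adduct; if the opposite sense operated, (S)-2-methylpropane-2-sulfinamide would be used instead.

**Route**

Step 1
Reactants: 1 N,N'-dimethylbutane-1,4-diamine; 2 acrylonitrile
Product: 3 3-{methyl[4-(methylamino)butyl]amino}propanenitrile
Conditions: 1 (4 equiv), 2 (1 equiv, slow addition), MeOH, 0 °C → rt; excess 1 distilled off
Reagents that add atoms: none
Why: Aza-Michael addition (cyanoethylation) of a secondary amine to acrylonitrile; the excess of the symmetrical diamine should keep double addition low, and unreacted 1 is recovered by distillation.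

Step 2
Reactants: 3 3-{methyl[4-(methylamino)butyl]amino}propanenitrile
Product: 4 N-{4-[(2-cyanoethyl)(methyl)amino]butyl}-N-methylformamide
Conditions: HCO2Et (neat), reflux
Reagents that add atoms: ethyl formate, CCOC=O
Why: N-formylation by aminolysis of ethyl formate; only the secondary amine of 3 can be acylated, the tertiary amine and the nitrile being inert.

Step 3
Reactants: 4 N-{4-[(2-cyanoethyl)(methyl)amino]butyl}-N-methylformamide
Product: 5 N-{4-[(3-aminopropyl)(methyl)amino]butyl}-N-methylformamide
Conditions: H2 (5 bar), Raney Ni, NH3 (7 M in MeOH), rt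
Reagents that add atoms: none
Why: Heterogeneous catalytic hydrogenation of the nitrile to the primary amine, with ammonia suppressing secondary-amine formation; the formamide and the tertiary amine should not react.

Step 4
Reactants: 6 decanal; 7 (R)-2-methylpropane-2-sulfinamide
Product: 8 (R,E)-N-decylidene-2-methylpropane-2-sulfinamide
Conditions: Ti(OEt)4 (2 equiv), THF, rt
Reagents that add atoms: none
Why: Ellman condensation of an aldehyde with tert-butanesulfinamide, Ti(OEt)4 acting as Lewis acid and water scavenger, should give the E-aldimine with the sulfur configuration retained.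

Step 5
Reactants: 8 (R,E)-N-decylidene-2-methylpropane-2-sulfinamide
Product: 9 methyl (3R)-3-{[(R)-tert-butylsulfinyl]amino}dodecanoate
Conditions: MeOAc, LiN(iPr)2, THF, −78 °C; ClTi(OiPr)3; then 8, −78 °C
Reagents that add atoms: methyl acetate, COC(C)=O
Why: Titanium-enolate Mannich-type addition to an N-sulfinyl aldimine through a closed chair transition state with titanium bound to the sulfinyl oxygen; the R-configured sulfur directs the enolate to one face of the C=N bond and should set C3 (the later C4 of the ring) as R with high diastereoselectivity.

Step 6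
Reactants: 9 methyl (3R)-3-{[(R)-tert-butylsulfinyl]amino}dodecanoate
Product: 10 methyl (3R)-3-{[(R)-tert-butylsulfinyl](methyl)amino}dodecanoate
Conditions: LiN(SiMe3)2 (1.05 equiv), THF/DMF, −40 °C; MeI, −40 → 0 °C
Reagents that add atoms: iodomethane, CI
Why: N-alkylation of the sulfinamide anion (SN2 on MeI); the sulfinamide N–H is much more acidic than the ester α-C–H, so one equivalent of base at low temperature should deprotonate nitrogen only and leave both stereocentres untouched.

Step 7
Reactants: 10 methyl (3R)-3-{[(R)-tert-butylsulfinyl](methyl)amino}dodecanoate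
Product: 11 methyl (3R)-3-(methylamino)dodecanoate hydrochloride
Conditions: HCl (4 M in dioxane), MeOH, 0 °C → rt
Reagents that add atoms: hydrogen chloride, Cl
Why: Acidic alcoholysis of the S–N bond removes the sulfinyl auxiliary; methanol matches the methyl ester, and the amine is kept as its hydrochloride so that it cannot condense with the ester.

Step 8
Reactants: 11 methyl (3R)-3-(methylamino)dodecanoate hydrochloride
Product: 12 methyl (3R)-3-[acetyl(methyl)amino]dodecanoate
Conditions: Ac2O, Et3N, DMAP (cat.), CH2Cl2, 0 °C → rt
Reagents that add atoms: acetic anhydride, CC(=O)OC(C)=O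
Why: N-acetylation of the liberated secondary amine (nucleophilic acyl substitution with DMAP catalysis); the acetyl group masks N5 and later supplies C6 and C7 of the ring.

Step 9
Reactants: 12 methyl (3R)-3-[acetyl(methyl)amino]dodecanoate
Product: 13 (3R)-3-[acetyl(methyl)amino]dodecanoic acid
Conditions: LiOH, THF/H2O, 0 °C → rt; then aq. HCl to pH 3
Reagents that add atoms: lithium hydroxide, [Li+].[OH-]
Why: Saponification of the methyl ester; the tertiary acetamide should be stable to LiOH at this temperature and the stereocentre is β to the carboxyl group and cannot epimerise by enolisation.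

Step 10
Reactants: 13 (3R)-3-[acetyl(methyl)amino]dodecanoic acid; 5 N-{4-[(3-aminopropyl)(methyl)amino]butyl}-N-methylformamide
Product: 15 (3R)-3-[acetyl(methyl)amino]-N-{3-[{4-[formyl(methyl)amino]butyl}(methyl)amino]propyl}dodecanamide, via benzotriazolyl ester 14 (not isolated)
Conditions: N,N'-diisopropylcarbodiimide (DIC), HOBt, CH2Cl2, 0 °C; then 5, rt
Reagents that add atoms: none
Why: Carbodiimide/HOBt amide coupling through the active ester 14; the formyl and acetyl groups mask both secondary nitrogens, so only the primary amine of 5 can be acylated.

Step 11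
Reactants: 15 (3R)-3-[acetyl(methyl)amino]-N-{3-[{4-[formyl(methyl)amino]butyl}(methyl)amino]propyl}dodecanamide
Product: 19 (4R)-5,9,14-trimethyl-4-nonyl-1,5,9,14-tetraazacycloheptadecan-2-one, via bis(O-silyl hemiaminal) 16 (not isolated), via vinylamine silyl acetal 17 (not isolated), via macrocyclic iminium acetate 18 (not isolated)
Conditions: IrCl(CO)(PPh3)2 (2 mol %), (HMe2Si)2O (4.5 equiv), toluene, rt; then slow addition into AcOH (10 equiv), MeCN (2 mM), 0 °C → rt; then NaBH(OAc)3 (4 equiv), rt
Reagents that add atoms: none
Why: Proposed new method: IrCl(CO)(PPh3)2 with (HMe2Si)2O should hydrosilylate only the two tertiary amides of 15 to the O-silyl hemiaminals 16; the acetyl-derived one loses silanol to the N-vinyl enamine 17, while the formyl-derived N,O-acetal has no α-hydrogen and stays as a latent methyleneiminium ion, which acetic acid at high dilution ionises so that the enamine β-carbon (former acetyl CH3, C7) attacks the CH2=N carbon (former formyl carbon, C8) in an intramolecular Mannich reaction to the cyclic iminium 18, reduced at C6 by NaBH(OAc)3 to 19. The closest known reaction types are the iridium/silane reductive functionalisation of tertiary amides (reductive Strecker, Mannich and nitro-Mannich reactions of the hemiaminals, and amide-to-enamine reduction) and the Mannich reaction of enamines with methyleneiminium salts; new is their union in one molecule so that two amide carbons are joined to each other. The 17-membered ring closes in a 17-endo-trig mode at the iminium carbon (enol-endo with respect to the enamine), and the 2 mM concentration should favour it over dimerisation. No stereocentre is formed, and C4 lies off the reaction path and should keep its R configuration. The step needs chemoselectivity and an unambiguous assignment of roles: the secondary N1–H lactam is inert to this catalyst system, only the acetyl-derived terminus can become a nucleophile, only the formyl-derived terminus is a non-enolisable electrophile, and the one-carbon electrophile is built into the substrate once, so a second aminomethylation cannot occur within the molecule. Hydride is added only after the C–C bond has formed, so that neither terminus is reduced to N-methyl or N-ethyl before it has reacted.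

**Compound list**

1 | N,N'-dimethylbutane-1,4-diamine | CNCCCCNC | starting material
2 | acrylonitrile | C=CC#N | starting material
3 | 3-{methyl[4-(methylamino)butyl]amino}propanenitrile | CNCCCCN(C)CCC#N | intermediate
4 | N-{4-[(2-cyanoethyl)(methyl)amino]butyl}-N-methylformamide | O=CN(C)CCCCN(C)CCC#N | intermediate
5 | N-{4-[(3-aminopropyl)(methyl)amino]butyl}-N-methylformamide | O=CN(C)CCCCN(C)CCCN | intermediate
6 | decanal | CCCCCCCCCC=O | starting material
7 | (R)-2-methylpropane-2-sulfinamide | CC(C)(C)[S@@](=O)N | starting material
8 | (R,E)-N-decylidene-2-methylpropane-2-sulfinamide | CCCCCCCCC/C=N/[S@](=O)C(C)(C)C | intermediate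
9 | methyl (3R)-3-{[(R)-tert-butylsulfinyl]amino}dodecanoate | CCCCCCCCC[C@@H](N[S@](=O)C(C)(C)C)CC(=O)OC | intermediate
10 | methyl (3R)-3-{[(R)-tert-butylsulfinyl](methyl)amino}dodecanoate | CCCCCCCCC[C@@H](N(C)[S@](=O)C(C)(C)C)CC(=O)OC | intermediate
11 | methyl (3R)-3-(methylamino)dodecanoate hydrochloride | CCCCCCCCC[C@@H](NC)CC(=O)OC.Cl | intermediate
12 | methyl (3R)-3-[acetyl(methyl)amino]dodecanoate | CCCCCCCCC[C@@H](N(C)C(C)=O)CC(=O)OC | intermediate
13 | (3R)-3-[acetyl(methyl)amino]dodecanoic acid | CCCCCCCCC[C@@H](N(C)C(C)=O)CC(=O)O | intermediate
14 | 1H-benzotriazol-1-yl (3R)-3-[acetyl(methyl)amino]dodecanoate (active ester, not isolated) | CCCCCCCCC[C@@H](N(C)C(C)=O)CC(=O)On1nnc2ccccc12 | intermediate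
15 | (3R)-3-[acetyl(methyl)amino]-N-{3-[{4-[formyl(methyl)amino]butyl}(methyl)amino]propyl}dodecanamide | CCCCCCCCC[C@@H](N(C)C(C)=O)CC(=O)NCCCN(C)CCCCN(C)C=O | intermediate
16 | bis(O-silyl hemiaminal) of 15: both tertiary amide C=O groups converted into CH–O–SiMe2–O–SiMe2H, both epimers at the acetyl-derived carbon (not isolated) | CCCCCCCCC[C@@H](N(C)C(C)O[Si](C)(C)O[SiH](C)C)CC(=O)NCCCN(C)CCCCN(C)CO[Si](C)(C)O[SiH](C)C | intermediate
17 | (3R)-3-[methyl(vinyl)amino]-N-{3-[methyl(4-{methyl[(1,1,3,3-tetramethyldisiloxanyloxy)methyl]amino}butyl)amino]propyl}dodecanamide (not isolated) | CCCCCCCCC[C@@H](N(C)C=C)CC(=O)NCCCN(C)CCCCN(C)CO[Si](C)(C)O[SiH](C)C | intermediate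
18 | macrocyclic N5=C6 iminium acetate, (4R)-5,9,14-trimethyl-4-nonyl-2-oxo-1,9,14-triaza-5-azoniacycloheptadec-5-ene acetate (not isolated) | CCCCCCCCC[C@@H]1CC(=O)NCCCN(C)CCCCN(C)CCC=[N+]1C.CC(=O)[O-] | intermediate
19 | (4R)-5,9,14-trimethyl-4-nonyl-1,5,9,14-tetraazacycloheptadecan-2-one | CCCCCCCCC[C@@H]1CC(=O)NCCCN(C)CCCCN(C)CCCN1C | target

**Step count and risks**

Total step count: 11. Longest linear sequence: 8 steps (steps 4 to 11, from decanal).

Steps most likely to fail:

Step 11 (proposed new method). Intermolecular Mannich coupling may outpace ring closure. The enamine terminus may self-condense or be hydrolysed before it meets the iminium carbon. The formyl-derived N,O-acetal may be over-reduced to an N-methyl group. The lactam N–H may trap an iminium ion as a cyclic aminal before hydride delivery. Fallback, from 15 back to 19, with the same bond closed at the amide oxidation level by known reaction types: the formyl group of 15 would be removed selectively by acidic methanolysis (HCl, MeOH, 50 °C) to give the secondary amine (3R)-3-[acetyl(methyl)amino]-N-[3-(methyl{4-(methylamino)butyl}amino)propyl]dodecanamide F1. Condensation of F1 with paraformaldehyde and one-pot silyl ketene aminal formation/Mukaiyama–Mannich ring closure (TMSOTf, iPr2NEt, CH2Cl2, high dilution) would give the macrocyclic β-amino amide (4R)-5,9,14-trimethyl-4-nonyl-1,5,9,14-tetraazacycloheptadecane-2,6-dione F2. Its tertiary C6 amide would then be reduced beside the secondary lactam (IrCl(CO)(PPh3)2, (HMe2Si)2O, toluene; then NaBH(OAc)3, AcOH) to 19.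

Step 6. The base may enolise the ester, which would lead to β-elimination of the sulfinamide (retro-aza-Michael, with loss of the stereocentre) or to C-methylation. Fallback, from 9 back to 11, by a Fukuyama sequence that avoids a strong base: the sulfinyl group of 9 would be cleaved first (HCl, MeOH) to methyl (3R)-3-aminododecanoate hydrochloride F3. Sulfonylation (2-nitrobenzenesulfonyl chloride, Et3N, CH2Cl2) would give methyl (3R)-3-[(2-nitrophenyl)sulfonylamino]dodecanoate F4, and methylation (MeI, K2CO3, DMF) would give methyl (3R)-3-[methyl(2-nitrophenylsulfonyl)amino]dodecanoate F5. Removal of the sulfonyl group (PhSH, K2CO3, MeCN) and treatment with HCl would give 11.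

Step 3. Reductive dimerisation to a secondary amine, transfer of the formyl group to the new primary amine, or loss of the cyanoethyl arm by retro-Michael reaction may erode the yield. Fallback, from 1 back to 5, with the primary amine brought in by a Gabriel synthesis instead of a nitrile reduction: mono-formylation of 1 (HCO2Et, excess 1) would give N-methyl-N-[4-(methylamino)butyl]formamide F6. Alkylation with N-(3-bromopropyl)phthalimide (K2CO3, MeCN, 60 °C) would give N-{4-[[3-(1,3-dioxoisoindolin-2-yl)propyl](methyl)amino]butyl}-N-methylformamide F7, and hydrazinolysis (N2H4·H2O, EtOH, rt) would give 5.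

**Further compounds**

F1 | step 11 | (3R)-3-[acetyl(methyl)amino]-N-[3-(methyl{4-(methylamino)butyl}amino)propyl]dodecanamide | CCCCCCCCC[C@@H](N(C)C(C)=O)CC(=O)NCCCN(C)CCCCNC
F2 | step 11 | (4R)-5,9,14-trimethyl-4-nonyl-1,5,9,14-tetraazacycloheptadecane-2,6-dione | CCCCCCCCC[C@@H]1CC(=O)NCCCN(C)CCCCN(C)CCC(=O)N1C
F3 | step 6 | methyl (3R)-3-aminododecanoate hydrochloride | CCCCCCCCC[C@@H](N)CC(=O)OC.Cl
F4 | step 6 | methyl (3R)-3-[(2-nitrophenyl)sulfonylamino]dodecanoate | CCCCCCCCC[C@@H](NS(=O)(=O)c1ccccc1[N+](=O)[O-])CC(=O)OC
F5 | step 6 | methyl (3R)-3-[methyl(2-nitrophenylsulfonyl)amino]dodecanoate | CCCCCCCCC[C@@H](N(C)S(=O)(=O)c1ccccc1[N+](=O)[O-])CC(=O)OC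
F6 | step 3 | N-methyl-N-[4-(methylamino)butyl]formamide | CNCCCCN(C)C=O
F7 | step 3 | N-{4-[[3-(1,3-dioxoisoindolin-2-yl)propyl](methyl)amino]butyl}-N-methylformamide | O=CN(C)CCCCN(C)CCCN1C(=O)c2ccccc2C1=O
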